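Numbering used throughout: O1 is the ring oxygen bonded to the aryl-bearing carbon C2, C3 carries the methyl group, O4 is bonded to C3, C4a and C8a are the fused aromatic carbons, and the allyl group sits on C7 (para to O4, meta to O1). With this numbering the target is (2R,3S), which places the aryl and methyl groups cis.

Assumption: 1-(3,4,5-trimethoxyphenyl)propan-1-one, 2-bromo-4-chlorophenol and allylboronic acid pinacol ester are taken as catalogue compounds.

## Structural features

The target is a 1,4-benzodioxane neolignan. A benzene ring (ring A) is fused through O1 and O4 to a 1,4-dioxane ring (ring B). C2 carries a 3,4,5-trimethoxyphenyl group (ring C), C3 a methyl group and C7 an allyl group. The two ring oxygens are not equivalent: O4 is para and O1 meta to the allyl group, so the orientation of ring B on ring A must be controlled. C2 and C3 are adjacent stereocentres (2R,3S) with aryl and methyl cis, which forces one of them pseudoaxial and makes this the less stable diastereomer. The C2–O1 bond is a benzylic aryl ether next to a para-methoxy-substituted arene, so acid can ionise it and reclose it to the trans isomer; once the stereocentres are set, acidic conditions must be avoided. The allyl group is a terminal alkene that would be reduced by any hydrogenation and can migrate into conjugation under metal hydride or strong base conditions. The real difficulty is the cis C2/C3 pair in absolute sense, on a ring that keeps no carbonyl or other handle. The key step exploits the fact that C2–H and C3–H lie on the same face of ring B between O1 and O4, which is the signature of a syn addition of H2 to a C2=C3 enediol diether.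

## Logic of the disconnections

8 is cut at the C7–CH2 bond into 6 and 7. The terminal alkene cannot coexist with the hydrogenation that sets the stereocentres, so it is introduced last, with a chloride marking C7 until then. The gain is that all earlier steps are free of the fragile allyl group. The forward step must couple an electron-rich aryl chloride under non-acidic conditions, without migration of the double bond and without touching C2.

6 is cut at the C2–H and C3–H bonds, leading back to 5. Both stereocentres disappear together, and the precursor is a flat, achiral ring with a tetrasubstituted C2=C3 bond. The gain is the largest of the route: no stereocentre has to be carried, protected or relayed before this point. The forward step must add H2 suprafacially and with face selectivity to a tetrasubstituted olefin, and must spare the aryl chloride and the benzylic C–O bond.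

5 is cut at the O1–C8a bond, leading back to 4. The enol oxygen of a ketone becomes O1, so ring B is closed by an aryl C–O bond formation and not by a condensation. The gain is an acyclic ketone that needs no catechol and no phenol protecting group. The forward step must react at C–Br and not at C–Cl; attack through carbon is excluded because it would form a four-membered ring.

4 is cut at the O4–C3 bond into 2 and 3. The substitution pattern of 3 fixes the regiochemistry of ring A: its oxygen becomes O4, its ortho bromine marks C8a and its para chlorine marks C7. The forward step is a simple SN2 etherification at an activated secondary bromide.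

2 is cut at the C–Br bond, leading back to 1. The forward step must brominate the α-carbon of the ketone and not the electron-rich ring.

## Other disconnections considered

Alternative 1: The first plan to come to mind cuts O1–C2 and closes ring B by an intramolecular Mitsunobu etherification, with inversion at the benzylic carbon, of the threo phenol-alcohol A1. Ring C stabilises a benzylic cation, so the activated alcohol can ionise and leak to the more stable trans isomer with erosion at C2. A1 also needs its two stereocentres set in separate operations (a lactate ester as chiral pool, then a threo-selective reduction of a racemisation-prone α-aryloxy ketone) and a protecting group on the phenol, which comes to seven or more steps. The chosen plan sets both centres in one operation on an achiral intermediate and needs no protecting group.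

Alternative 2: A biomimetic cut of both O1–C2 and O4–C3 would join the ortho-quinone A2 and the Z-configured propenylarene A3 in a hetero-Diels–Alder reaction. The remote allyl group gives little bias between the two orientations of the quinone, so the O1/O4 regiochemistry is uncontrolled. Bond formation is likely asynchronous through a benzylic cation stabilised by ring C, which allows rotation and loss of the cis relationship. There is no element for absolute control, A2 is prone to dimerisation, and A3 needs its own Z-selective synthesis. The chosen plan controls regiochemistry through the substitution pattern of one phenol and stereochemistry through one catalyst.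

Alternative 3: A cut of O1–C2 by SN2 opening of the trans-epoxide A4 at its benzylic carbon with the bromophenol A5 would give the erythro hydroxy ether A6, and a copper-catalysed aryl etherification would then close O4–C4a with retention. Under acid, the benzylic carbon of A4 opens through a cation and loses stereochemical integrity, and A4 is prone to rearrangement to a ketone. Under base, the two secondary epoxide carbons are poorly distinguished. A5 is not a catalogue compound, and its allyl group would have to survive hot basic copper conditions. The chosen plan has no stereospecific substitution at the sensitive benzylic carbon.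

Key step: step 4

## Route

Step 1
Reactants: 1 1-(3,4,5-trimethoxyphenyl)propan-1-one
Product: 2 rac-2-bromo-1-(3,4,5-trimethoxyphenyl)propan-1-one
Conditions: CuBr2 (2.1 equiv), EtOAc/CHCl3 1:1, reflux
Reagents that add atoms: copper dibromide, Br[Cu]Br
Why: α-Bromination of an aryl ketone through its enol (King–Ostrum conditions); CuBr2 attacks the enolisable α-CH2 and should spare the trimethoxyarene that free bromine could substitute; the new stereocentre is racemic and is erased in step 3.

Step 2
Reactants: 2 rac-2-bromo-1-(3,4,5-trimethoxyphenyl)propan-1-one; 3 2-bromo-4-chlorophenol
Product: 4 rac-2-(2-bromo-4-chlorophenoxy)-1-(3,4,5-trimethoxyphenyl)propan-1-one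
Conditions: K2CO3 (1.5 equiv), acetone, 55 °C
Reagents that add atoms: none
Why: Williamson ether synthesis, an SN2 displacement of an activated α-bromo ketone by a phenoxide; it fixes the regiochemistry of ring A, because the phenol oxygen becomes O4, the ortho C–Br carbon becomes C8a and the para chlorine marks C7.

Step 3
Reactants: 4 rac-2-(2-bromo-4-chlorophenoxy)-1-(3,4,5-trimethoxyphenyl)propan-1-one
Product: 5 7-chloro-3-methyl-2-(3,4,5-trimethoxyphenyl)-1,4-benzodioxine
Conditions: CuI (10 mol %), 1,10-phenanthroline (20 mol %), Cs2CO3 (2 equiv), toluene, 110 °C, argon
Reagents that add atoms: none
Why: Intramolecular Ullmann-type O-arylation of a ketone enolate, the reaction type used to make benzofurans and 4H-chromenes from 2-haloaryl ketones; ring B closes through oxygen as a six-membered ring because C-arylation would need a four-membered ring, the C–Br bond reacts while C–Cl is inert to the copper catalyst, and the racemic centre becomes the sp2 carbon C3.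

Step 4
Reactants: 5 7-chloro-3-methyl-2-(3,4,5-trimethoxyphenyl)-1,4-benzodioxine
Product: 6 (2R,3S)-7-chloro-3-methyl-2-(3,4,5-trimethoxyphenyl)-2,3-dihydro-1,4-benzodioxine
Conditions: [Ir(cod)(L*)][B(C6H3-3,5-(CF3)2)4] (2 mol %; L* = iPr-PHOX, 2-[2-(diphenylphosphino)phenyl]-4-isopropyl-4,5-dihydrooxazole, enantiomer chosen to give 2R,3S), H2 (50 bar), CH2Cl2, 25 °C
Reagents that add atoms: none
Why: Proposed new method: asymmetric hydrogenation of a tetrasubstituted 2-aryl-3-alkyl-1,4-benzodioxine has not been shown, the closest known reaction types being the iridium-catalysed asymmetric hydrogenation of 2-monosubstituted 1,4-benzodioxines and the iridium P,N-catalysed asymmetric hydrogenation of tetrasubstituted cyclic aryl olefins and of cyclic enol ethers. Mechanistically, H2 removes cyclooctadiene from the precatalyst and gives a cationic iridium dihydride that binds the electron-rich C2=C3 bond, and migratory insertion followed by C–H reductive elimination (a trivalent/pentavalent iridium cycle) transfers both hydrogens from the metal to one face. Because the olefin is locked in ring B, this suprafacial delivery can only give the cis pair, so the relative configuration at C2 and C3 is fixed by mechanism and not by a selectivity. The absolute configuration is set by the ligand, which distinguishes the enantiotopic faces through the difference between the flat C2 aryl group and the small C3 methyl group in its quadrants; the sense of induction is assigned on the first run and the ligand antipode chosen so that the 2R,3S enantiomer results. No ring is closed in this step. The substrate helps: two of the four olefin substituents are ring oxygens, so the steric demand is close to that of a trisubstituted olefin, and conjugation with ring C and two oxygen lone pairs makes the olefin a good ligand for the cationic metal. The step needs C=C reduction without C–Cl or benzylic C–O cleavage and without an ionic protonation/hydride-transfer pathway through the C2 oxocarbenium ion that could leak to trans; a homogeneous iridium catalyst, the non-basic solvent CH2Cl2, the weakly coordinating borate anion and the absence of added acid are meant to secure this.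

Step 5
Reactants: 6 (2R,3S)-7-chloro-3-methyl-2-(3,4,5-trimethoxyphenyl)-2,3-dihydro-1,4-benzodioxine; 7 2-allyl-4,4,5,5-tetramethyl-1,3,2-dioxaborolane
Product: 8 (2R,3S)-7-allyl-3-methyl-2-(3,4,5-trimethoxyphenyl)-2,3-dihydro-1,4-benzodioxine
Conditions: Pd(OAc)2 (5 mol %), XPhos (10 mol %), K3PO4 (3 equiv), THF/H2O 10:1, 60 °C
Reagents that add atoms: none
Why: Suzuki–Miyaura allylation of an aryl chloride with a bulky biarylphosphine ligand, which permits oxidative addition of zerovalent palladium to the electron-rich C–Cl bond at moderate temperature; the basic, non-acidic medium leaves the benzylic C2–O1 bond and both stereocentres untouched, and the low temperature limits migration of the allyl double bond.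

## Compound list

1 | 1-(3,4,5-trimethoxyphenyl)propan-1-one | CCC(=O)c1cc(OC)c(OC)c(OC)c1 | starting material
2 | rac-2-bromo-1-(3,4,5-trimethoxyphenyl)propan-1-one | CC(Br)C(=O)c1cc(OC)c(OC)c(OC)c1 | intermediate
3 | 2-bromo-4-chlorophenol | Oc1ccc(Cl)cc1Br | starting material
4 | rac-2-(2-bromo-4-chlorophenoxy)-1-(3,4,5-trimethoxyphenyl)propan-1-one | CC(Oc1ccc(Cl)cc1Br)C(=O)c1cc(OC)c(OC)c(OC)c1 | intermediate
5 | 7-chloro-3-methyl-2-(3,4,5-trimethoxyphenyl)-1,4-benzodioxine | CC1=C(c2cc(OC)c(OC)c(OC)c2)Oc2cc(Cl)ccc2O1 | intermediate
6 | (2R,3S)-7-chloro-3-methyl-2-(3,4,5-trimethoxyphenyl)-2,3-dihydro-1,4-benzodioxine | Clc1ccc2c(c1)O[C@H](c1cc(OC)c(OC)c(OC)c1)[C@H](C)O2 | intermediate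
7 | 2-allyl-4,4,5,5-tetramethyl-1,3,2-dioxaborolane (allylboronic acid pinacol ester) | C=CCB1OC(C)(C)C(C)(C)O1 | starting material
8 | (2R,3S)-7-allyl-3-methyl-2-(3,4,5-trimethoxyphenyl)-2,3-dihydro-1,4-benzodioxine | C=CCc1ccc2c(c1)O[C@H](c1cc(OC)c(OC)c(OC)c1)[C@H](C)O2 | target

## Step count and least certain steps

Total step count: 5. Longest linear sequence: 5 steps (1 → 2 → 4 → 5 → 6 → 8).

**Step 4 (key step, proposed new method).** Three things are most likely to go wrong:
- slow or incomplete turnover at the tetrasubstituted olefin;
- insufficient enantiofacial discrimination between the aryl and methyl termini;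
- leakage through an acid-mediated protonation/hydride-transfer pathway, which would lose the mechanistic guarantee of cis addition and could also epimerise C2 after reduction.

**Step 3.** The enolate O-arylation may be slow for a six-membered closure through a hindered, fully substituted enolate. Reductive loss of bromine or base-induced degradation of the α-aryloxy ketone could then compete.

Fallback, setting out from 2 and returning at 5, forms O1–C2 by carbonyl addition instead of aryl C–O coupling:
- Alkylation of 5-chloro-2-hydroxybenzaldehyde with 2 (K2CO3, acetone) would give 5-chloro-2-{[1-oxo-1-(3,4,5-trimethoxyphenyl)propan-2-yl]oxy}benzaldehyde F1.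
- Dakin oxidation (mCPBA, CH2Cl2) would give the aryl formate 5-chloro-2-{[1-oxo-1-(3,4,5-trimethoxyphenyl)propan-2-yl]oxy}phenyl formate F2.
- Methanolysis (K2CO3, MeOH) would release the phenol, which should close on the ketone to the cyclic hemiketal 7-chloro-3-methyl-2-(3,4,5-trimethoxyphenyl)-2,3-dihydro-1,4-benzodioxin-2-ol F3.
- Acid-catalysed dehydration (p-TsOH, toluene, water separator) would give 5.

**Step 5.** Oxidative addition to the electron-rich aryl chloride may be sluggish. A palladium hydride formed along the way could move the allyl double bond into conjugation with ring A.

Fallback, setting out from 6 and returning at 8, reverses the polarity of the partners. Miyaura borylation of 6 (B2pin2, Pd(OAc)2, XPhos, KOAc, dioxane, 100 °C) would give the aryl boronate (2R,3S)-3-methyl-7-(4,4,5,5-tetramethyl-1,3,2-dioxaborolan-2-yl)-2-(3,4,5-trimethoxyphenyl)-2,3-dihydro-1,4-benzodioxine F4. Coupling of F4 with allyl bromide through a π-allylpalladium intermediate (Pd(PPh3)4, K2CO3, THF/H2O, 50 °C) would give 8.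

## Further compounds

F1 | step 3 | rac-5-chloro-2-{[1-oxo-1-(3,4,5-trimethoxyphenyl)propan-2-yl]oxy}benzaldehyde | CC(Oc1ccc(Cl)cc1C=O)C(=O)c1cc(OC)c(OC)c(OC)c1
F2 | step 3 | rac-5-chloro-2-{[1-oxo-1-(3,4,5-trimethoxyphenyl)propan-2-yl]oxy}phenyl formate | CC(Oc1ccc(Cl)cc1OC=O)C(=O)c1cc(OC)c(OC)c(OC)c1
F3 | step 3 | 7-chloro-3-methyl-2-(3,4,5-trimethoxyphenyl)-2,3-dihydro-1,4-benzodioxin-2-ol (mixture of diastereomers) | CC1Oc2ccc(Cl)cc2OC1(O)c1cc(OC)c(OC)c(OC)c1
F4 | step 5 | (2R,3S)-3-methyl-7-(4,4,5,5-tetramethyl-1,3,2-dioxaborolan-2-yl)-2-(3,4,5-trimethoxyphenyl)-2,3-dihydro-1,4-benzodioxine | CC1(C)OB(OC1(C)C)c1ccc2c(c1)O[C@H](c1cc(OC)c(OC)c(OC)c1)[C@H](C)O2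
A1 | alternative 1 | (1S,2S)-2-(4-allyl-2-hydroxyphenoxy)-1-(3,4,5-trimethoxyphenyl)propan-1-ol | O[C@@H](c1cc(OC)c(OC)c(OC)c1)[C@H](C)Oc1ccc(CC=C)cc1O
A2 | alternative 2 | 4-allyl-1,2-benzoquinone | C=CCC1=CC(=O)C(=O)C=C1
A3 | alternative 2 | (Z)-1,2,3-trimethoxy-5-(prop-1-en-1-yl)benzene | C/C=C\c1cc(OC)c(OC)c(OC)c1
A4 | alternative 3 | (2S,3S)-2-methyl-3-(3,4,5-trimethoxyphenyl)oxirane | C[C@@H]1O[C@H]1c1cc(OC)c(OC)c(OC)c1
A5 | alternative 3 | 5-allyl-2-bromophenol | C=CCc1ccc(Br)c(O)c1
A6 | alternative 3 | (1R,2S)-1-(5-allyl-2-bromophenoxy)-1-(3,4,5-trimethoxyphenyl)propan-2-ol | C=CCc1ccc(Br)c(c1)O[C@H](c1cc(OC)c(OC)c(OC)c1)[C@H](C)O
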